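Ring A is disconnected at C1–C2 and C4–C5 (labdane numbering). The precursor is a ring B keto aldehyde in which C1 is a formyl group on the quaternary C10 and C5 is the ring ketone, so the two electrophilic carbons are 1,3-related across C10, the feature the key step exploits; methyl acetoacetate supplies C2–C3–C4 with C19 as its ester. In one flask the acetoacetate dianion adds through C2 to the aldehyde and the β-keto ester then condenses through C4 with the C5 ketone, closing ring A as a cross-conjugated dienone ester. From this array one reductive methylation sets C5 and quaternary C4; the C3 oxygen is removed and the Z side chain is attached by B-alkyl Suzuki coupling.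

Key step: step 6

Remark: labdane numbering is used throughout (C1–C10 decalin, C11–C16 side chain, C17 on C8, C18 = 4α-methyl, C19 = 4β-carbon, C20 = 10β-methyl); α/β refer to the normal series defined by the SMILES strings.

Step 1
Reactants: 1 1,4-dioxaspiro[4.5]deca-6,9-dien-8-one (p-benzoquinone mono(ethylene ketal)); 2 potassium vinyltrifluoroborate
Product: 3 (S)-4,4-(ethylenedioxy)-5-vinylcyclohex-2-en-1-one
Conditions: [Rh(cod)2]BF4 (3 mol %), (S)-BINAP (3.3 mol %), 2 (1.2 equiv), Et3N, toluene/H2O (4:1), 80 °C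
Reagents that add atoms: none
Why: Rhodium-catalysed asymmetric 1,4-addition (Hayashi–Miyaura type) of the vinyl group to one enone arm of the symmetric dienone; (S)-BINAP should select arm and face in the same sense as for 2-cyclohexenone, giving C9 as (S), and Et3N protects the acid-labile ketal.

Step 2
Reactants: 3 (S)-4,4-(ethylenedioxy)-5-vinylcyclohex-2-en-1-one
Product: 4 (5R,6R)-4,4-(ethylenedioxy)-6-methyl-5-vinylcyclohex-2-en-1-one (trans; the C6 epimer serves equally)
Conditions: LiN(i-Pr)2 (1.1 equiv), THF, −78 °C; MeI, −78 → −40 °C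
Reagents that add atoms: iodomethane CI
Why: Kinetic α′-enolate alkylation of an enone; only C10 can be deprotonated because the γ-carbon is the ketal carbon, and the new centre is re-enolized in step 3.

Step 3
Reactants: 4 (5R,6R)-4,4-(ethylenedioxy)-6-methyl-5-vinylcyclohex-2-en-1-one
Product: 5 (5R,6S)-4,4-(ethylenedioxy)-6-(hydroxymethyl)-6-methyl-5-vinylcyclohex-2-en-1-one
Conditions: LiN(i-Pr)2 (1.2 equiv), THF, −78 → −40 °C; CH2O (g), −78 °C; AcOH quench at −78 °C
Reagents that add atoms: formaldehyde C=O
Why: Aldol addition of the fully substituted α′-enolate to formaldehyde, directed to C10 because the other α-carbon is vinylic; the electrophile should enter anti to the adjacent vinyl group, so the quaternary C10 carries CH2OH trans and CH3 cis to vinyl.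

Step 4
Reactants: 5 (5R,6S)-4,4-(ethylenedioxy)-6-(hydroxymethyl)-6-methyl-5-vinylcyclohex-2-en-1-one
Product: 6 (2S,3R)-4,4-(ethylenedioxy)-2-(hydroxymethyl)-2-methyl-3-vinylcyclohexan-1-one
Conditions: [(Ph3P)CuH]6 (0.5 equiv), toluene, H2O (5 equiv), 23 °C
Reagents that add atoms: none
Why: Copper hydride conjugate reduction removes the enone C=C that served as regiocontrol element, leaves the isolated vinyl group alone and is neutral enough to avoid retro-aldol loss of the hydroxymethyl group.

Step 5
Reactants: 6 (2S,3R)-4,4-(ethylenedioxy)-2-(hydroxymethyl)-2-methyl-3-vinylcyclohexan-1-one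
Product: 7 (1S,2R)-3,3-(ethylenedioxy)-1-methyl-6-oxo-2-vinylcyclohexane-1-carbaldehyde
Conditions: Dess–Martin periodinane (1.3 equiv), CH2Cl2, 0 → 23 °C
Reagents that add atoms: none
Why: Dess–Martin oxidation of the neopentyl primary alcohol under non-basic conditions; the quaternary C10 cannot enolize, so no epimerization is possible.

Step 6
Reactants: 7 (1S,2R)-3,3-(ethylenedioxy)-1-methyl-6-oxo-2-vinylcyclohexane-1-carbaldehyde; 8 methyl acetoacetate
Product: 11 methyl 8,8-(ethylenedioxy)-3-oxo-13,14,15,16,17,18-hexanorlabda-1,4,11-trien-19-oate (9β-vinyl, 10β-methyl), via aldol adduct 9 (not isolated), via hydroxy enone 10 (not isolated)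
Conditions: 8 (1.3 equiv), NaH then n-BuLi, THF, 0 °C; add 7, −78 °C; AcOH, −78 °C; then pyrrolidine (0.3 equiv), AcOH, 4 Å MS, 23 → 55 °C (same flask)
Reagents that add atoms: none
Why: The acetoacetate dianion attacks the aldehyde C1 through its terminal carbon C2 (aldol addition, C1–C2 bond) to give 9; pyrrolidinium acetate then turns the β-keto ester into its enamino ester, whose α-carbon C4 adds to the C5 ketone, and two dehydrations (Knoevenagel to C4=C5 in 10, then E1cB loss of the C1 hydroxyl) should deliver 11. The closest known reaction type is the [3+3] cyclocondensation of acetoacetate 1,3-dianion equivalents with 1,3-dicarbonyl electrophiles, that is a γ-aldol followed by a Robinson-type Knoevenagel closure. Ring A is closed by a 6-(enolendo)-exo-trig aldol attack of C4 on the C5 carbonyl. No stereocentre is created, C9 and C10 cannot enolize, and the quaternary C10 blocks aromatization so the product stops at the cross-conjugated dienone. The step needs regioselectivity (C2 to C1, C4 to C5): the dianion is most nucleophilic at C2 and prefers the aldehyde over the hindered ketone, and only closure through C4 gives a six-membered ring. The cold acidic quench before the amine stage is meant to suppress retro-aldol cleavage of the C1–C10 bond.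

Step 7
Reactants: 11 methyl 8,8-(ethylenedioxy)-3-oxo-13,14,15,16,17,18-hexanorlabda-1,4,11-trien-19-oate
Product: 12 methyl 8,8-(ethylenedioxy)-3-oxo-13,14,15,16,17-pentanorlabda-1,11-dien-19-oate (5α-H, 4α-CH3, 4β-CO2Me)
Conditions: Li (2.2 equiv), NH3/THF, t-BuOH (1.0 equiv), −78 °C; isoprene; NH3 removed; MeI, THF, −78 → 0 °C
Reagents that add atoms: iodomethane CI
Why: Birch-type dissolving-metal reductive alkylation: the doubly activated C4=C5 bond takes up two electrons, axial protonation at C5 gives the trans ring fusion, and the resulting β-keto ester enolate (which also protects the C1=C2 enone from reduction) is methylated on the α-face anti to the axial 10β-methyl, leaving CO2Me axial as C19.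

Step 8
Reactants: 12 methyl 8,8-(ethylenedioxy)-3-oxo-13,14,15,16,17-pentanorlabda-1,11-dien-19-oate
Product: 14 methyl 8,8-(ethylenedioxy)-3β-hydroxy-13,14,15,16,17-pentanorlabd-11-en-19-oate, via saturated ketone 13 (not isolated)
Conditions: LiBH(s-Bu)3 (1.2 equiv), THF, −78 °C; then MeOH, NaBH4, −78 → 0 °C
Reagents that add atoms: none
Why: Conjugate hydride reduction of the β-unsubstituted, carbonyl-hindered enone by the bulky borohydride, then NaBH4 reduction of the released ketone; the C3 configuration is irrelevant because this oxygen is removed.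

Step 9
Reactants: 14 methyl 8,8-(ethylenedioxy)-3β-hydroxy-13,14,15,16,17-pentanorlabd-11-en-19-oate
Product: 15 3-O-(imidazol-1-ylthiocarbonyl) derivative of 14
Conditions: 1,1'-thiocarbonyldiimidazole (3 equiv), DMAP (0.3 equiv), toluene, 100 °C
Reagents that add atoms: 1,1'-thiocarbonyldiimidazole S=C(n1ccnc1)n1ccnc1
Why: Thioacylation of the hindered secondary alcohol prepares the Barton–McCombie deoxygenation; the neutral conditions avoid retro-aldol cleavage of the β-hydroxy ester.

Step 10
Reactants: 15 3-O-(imidazol-1-ylthiocarbonyl) derivative of 14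
Product: 16 methyl 8,8-(ethylenedioxy)-13,14,15,16,17-pentanorlabd-11-en-19-oate
Conditions: Bu3SnH (2 equiv), AIBN (0.2 equiv), toluene, 110 °C
Reagents that add atoms: none
Why: Barton–McCombie radical deoxygenation; the secondary C3 radical should be reduced by the tin hydride long before it can reach the remote vinyl group.

Step 11
Reactants: 16 methyl 8,8-(ethylenedioxy)-13,14,15,16,17-pentanorlabd-11-en-19-oate
Product: 17 8,8-(ethylenedioxy)-13,14,15,16,17-pentanorlabd-11-en-19-ol
Conditions: LiAlH4 (3 equiv), THF, 0 → 66 °C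
Reagents that add atoms: none
Why: Hydride reduction of the hindered axial ester to the neopentyl C19 alcohol; ketal and vinyl group are inert.

Step 12
Reactants: 18 ethyl but-2-ynoate
Product: 19 ethyl (Z)-3-iodobut-2-enoate
Conditions: NaI (1.6 equiv), AcOH, 115 °C
Reagents that add atoms: sodium iodide [Na+].[I-]
Why: Conjugate hydroiodination of the ynoate (iodide addition, then anti protonation) should give the Z-iodoenoate with iodine cis to the ester.

Step 13
Reactants: 17 8,8-(ethylenedioxy)-13,14,15,16,17-pentanorlabd-11-en-19-ol; 19 ethyl (Z)-3-iodobut-2-enoate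
Product: 21 ethyl (13Z)-8,8-(ethylenedioxy)-19-hydroxy-17-norlabd-13-en-15-oate, via alkylborane 20 (not isolated)
Conditions: 9-BBN (2.5 equiv), THF, 23 °C; then 19 (1.3 equiv), Pd(dppf)Cl2 (5 mol %), AsPh3, K3PO4 (3 M aq.), DMF, 23 °C
Reagents that add atoms: none
Why: Anti-Markovnikov hydroboration of the only alkene (the hydroxyl is carried as its borinate and freed on work-up), then B-alkyl Suzuki–Miyaura coupling with retention of the vinyl iodide geometry, so C12 ends cis to the ester (13Z).

Step 14
Reactants: 21 ethyl (13Z)-8,8-(ethylenedioxy)-19-hydroxy-17-norlabd-13-en-15-oate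
Product: 22 ethyl (13Z)-19-hydroxy-8-oxo-17-norlabd-13-en-15-oate
Conditions: HCl (1 M aq.), THF, 23 °C
Reagents that add atoms: water O
Why: Acid hydrolysis of the dioxolane; C9 next to the new ketone already carries the thermodynamically preferred equatorial side chain, so enolization cannot degrade it.

Step 15
Reactants: 22 ethyl (13Z)-19-hydroxy-8-oxo-17-norlabd-13-en-15-oate
Product: 23 ethyl (13Z)-19-hydroxylabda-8(17),13-dien-15-oate
Conditions: Ph3PCH3Br (4 equiv), KOt-Bu (3.8 equiv), THF, 23 → 60 °C
Reagents that add atoms: methyltriphenylphosphonium bromide C[P+](c1ccccc1)(c1ccccc1)c1ccccc1.[Br-]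
Why: Wittig methylenation of the hindered C8 ketone; excess ylide compensates for the free hydroxyl and the trisubstituted enoate is not attacked.

Step 16
Reactants: 23 ethyl (13Z)-19-hydroxylabda-8(17),13-dien-15-oate
Product: 24 (13Z)-19-hydroxylabda-8(17),13-dien-15-oic acid
Conditions: LiOH·H2O (5 equiv), THF/MeOH/H2O, 40 °C; then 1 M HCl to pH 3
Reagents that add atoms: lithium hydroxide [Li+].[OH-]
Why: Saponification of the ethyl ester under mild conditions that should not isomerize the Z enoate or the exocyclic alkene.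

Step 17
Reactants: 24 (13Z)-19-hydroxylabda-8(17),13-dien-15-oic acid
Product: 25 (13Z)-19-acetoxylabda-8(17),13-dien-15-oic acid (CNP0360430.3)
Conditions: Ac2O (3 equiv), pyridine, DMAP (5 mol %), 0 → 23 °C; then H2O
Reagents that add atoms: acetic anhydride CC(=O)OC(C)=O
Why: Nucleophile-catalysed acetylation of the primary alcohol; any mixed anhydride formed at C15 is hydrolysed during the aqueous work-up.

Compound list
1 | 1,4-dioxaspiro[4.5]deca-6,9-dien-8-one | O=C1C=CC2(OCCO2)C=C1 | starting material
2 | potassium vinyltrifluoroborate | C=C[B-](F)(F)F.[K+] | starting material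
3 | (S)-4,4-(ethylenedioxy)-5-vinylcyclohex-2-en-1-one | O=C1C=CC2(OCCO2)[C@H](C=C)C1 | intermediate
4 | (5R,6R)-4,4-(ethylenedioxy)-6-methyl-5-vinylcyclohex-2-en-1-one | O=C1C=CC2(OCCO2)[C@H](C=C)[C@H]1C | intermediate
5 | (5R,6S)-4,4-(ethylenedioxy)-6-(hydroxymethyl)-6-methyl-5-vinylcyclohex-2-en-1-one | O=C1C=CC2(OCCO2)[C@H](C=C)[C@@]1(C)CO | intermediate
6 | (2S,3R)-4,4-(ethylenedioxy)-2-(hydroxymethyl)-2-methyl-3-vinylcyclohexan-1-one | O=C1CCC2(OCCO2)[C@H](C=C)[C@@]1(C)CO | intermediate
7 | (1S,2R)-3,3-(ethylenedioxy)-1-methyl-6-oxo-2-vinylcyclohexane-1-carbaldehyde | O=C1CCC2(OCCO2)[C@H](C=C)[C@@]1(C)C=O | intermediate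
8 | methyl acetoacetate | CC(=O)CC(=O)OC | starting material
9 | methyl 5-[(1S,2R)-3,3-(ethylenedioxy)-1-methyl-6-oxo-2-vinylcyclohexyl]-5-hydroxy-3-oxopentanoate (C1 carbinol epimers) | O=C1CCC2(OCCO2)[C@H](C=C)[C@@]1(C)C(O)CC(=O)CC(=O)OC | intermediate
10 | methyl 8,8-(ethylenedioxy)-1-hydroxy-3-oxo-13,14,15,16,17,18-hexanorlabda-4,11-dien-19-oate (C1 epimers) | O3CCOC31CCC2=C(C(=O)OC)C(=O)CC(O)[C@]2(C)[C@H]1C=C | intermediate
11 | methyl 8,8-(ethylenedioxy)-3-oxo-13,14,15,16,17,18-hexanorlabda-1,4,11-trien-19-oate | O3CCOC31CCC2=C(C(=O)OC)C(=O)C=C[C@]2(C)[C@H]1C=C | intermediate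
12 | methyl 8,8-(ethylenedioxy)-3-oxo-13,14,15,16,17-pentanorlabda-1,11-dien-19-oate | O3CCOC31CC[C@H]2[C@@](C)(C(=O)OC)C(=O)C=C[C@]2(C)[C@H]1C=C | intermediate
13 | methyl 8,8-(ethylenedioxy)-3-oxo-13,14,15,16,17-pentanorlabd-11-en-19-oate | O3CCOC31CC[C@H]2[C@@](C)(C(=O)OC)C(=O)CC[C@]2(C)[C@H]1C=C | intermediate
14 | methyl 8,8-(ethylenedioxy)-3β-hydroxy-13,14,15,16,17-pentanorlabd-11-en-19-oate | O3CCOC31CC[C@H]2[C@@](C)(C(=O)OC)[C@@H](O)CC[C@]2(C)[C@H]1C=C | intermediate
15 | methyl 8,8-(ethylenedioxy)-3β-[(imidazol-1-ylthiocarbonyl)oxy]-13,14,15,16,17-pentanorlabd-11-en-19-oate | O3CCOC31CC[C@H]2[C@@](C)(C(=O)OC)[C@@H](OC(=S)n4ccnc4)CC[C@]2(C)[C@H]1C=C | intermediate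
16 | methyl 8,8-(ethylenedioxy)-13,14,15,16,17-pentanorlabd-11-en-19-oate | O3CCOC31CC[C@H]2[C@@](C)(C(=O)OC)CCC[C@]2(C)[C@H]1C=C | intermediate
17 | 8,8-(ethylenedioxy)-13,14,15,16,17-pentanorlabd-11-en-19-ol | O3CCOC31CC[C@H]2[C@@](C)(CO)CCC[C@]2(C)[C@H]1C=C | intermediate
18 | ethyl but-2-ynoate | CC#CC(=O)OCC | starting material
19 | ethyl (Z)-3-iodobut-2-enoate | CCOC(=O)/C=C(/C)I | intermediate
20 | 12-(9-borabicyclo[3.3.1]nonan-9-yl) derivative of 17 carrying the 19-O-(9-borabicyclononyl) borinate | O3CCOC31CC[C@H]2[C@@](C)(COB4C5CCCC4CCC5)CCC[C@]2(C)[C@H]1CCB6C7CCCC6CCC7 | intermediate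
21 | ethyl (13Z)-8,8-(ethylenedioxy)-19-hydroxy-17-norlabd-13-en-15-oate | O3CCOC31CC[C@H]2[C@@](C)(CO)CCC[C@]2(C)[C@H]1CC/C(C)=C\C(=O)OCC | intermediate
22 | ethyl (13Z)-19-hydroxy-8-oxo-17-norlabd-13-en-15-oate | O=C1CC[C@H]2[C@@](C)(CO)CCC[C@]2(C)[C@H]1CC/C(C)=C\C(=O)OCC | intermediate
23 | ethyl (13Z)-19-hydroxylabda-8(17),13-dien-15-oate | C=C1CC[C@H]2[C@@](C)(CO)CCC[C@]2(C)[C@H]1CC/C(C)=C\C(=O)OCC | intermediate
24 | (13Z)-19-hydroxylabda-8(17),13-dien-15-oic acid | C=C1CC[C@H]2[C@@](C)(CO)CCC[C@]2(C)[C@H]1CC/C(C)=C\C(=O)O | intermediate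
25 | (13Z)-19-acetoxylabda-8(17),13-dien-15-oic acid | C=C1CC[C@H]2[C@@](C)(COC(C)=O)CCC[C@]2(C)[C@H]1CC/C(C)=C\C(=O)O | target

Total step count: 17. Longest linear sequence: 16 (steps 1–11 and 13–17; step 12 is a one-step branch).

Steps most likely to fail

Step 6. The β-hydroxy ketone stage may fragment by retro-aldol cleavage of the C1–C10 bond, or the δ-hydroxy-β-keto ester may lactonize before ring A closes. The fallback keeps the one-flask closure but starts with an olefination. It sets out from 7: the sodium dianion of methyl 4-(dimethoxyphosphoryl)-3-oxobutanoate (NaH, THF, 0 °C) undergoes a Horner–Wadsworth–Emmons reaction with the aldehyde to give the E-configured enone keto ester F1, which can no longer lose the C1 unit. Pyrrolidinium acetate added to the same flask adds reversibly to the enone to give the β-amino ketone F2, which lifts the E-geometry constraint. The enamino ester then closes onto the C5 ketone and pyrrolidine is eliminated, so the sequence comes back to the route at 11.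

Step 7. Electron transfer may not stop at the C4=C5 bond, so that the C1=C2 enone is also reduced and C2 is methylated. The fallback separates the two reductions and sets out from 11: conjugate reduction of the less hindered C1=C2 bond with [(Ph3P)CuH]6 (toluene, H2O, 23 °C) gives the mono-enone keto ester F3. Reductive methylation of F3 (Li, NH3/THF, t-BuOH; MeI), now without a competing enone, gives the saturated keto ester 13, and NaBH4 reduction as in the second stage of step 8 comes back to the route at 14.

Step 1. A second conjugate addition to the remaining enone arm (bis-vinylation) and loss of enantioselectivity at the temperature needed may erode the step. The fallback uses an acceptor with a single enone and sets out from 1: one hydride equivalent of [(Ph3P)CuH]6 gives the mono-enone 1,4-dioxaspiro[4.5]dec-6-en-8-one F4 (the copper dienolate resists a second reduction until work-up). The same rhodium/(S)-BINAP vinylation with 2 gives the saturated ketone (S)-6-vinyl-1,4-dioxaspiro[4.5]decan-8-one F5. Kinetic enolization on the unhindered side (LiN(i-Pr)2, Me3SiCl, THF, −78 °C) gives the silyl enol ether F6, and Saegusa–Ito dehydrogenation with Pd(OAc)2 in MeCN comes back to the route at 3.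

Further compounds
F1 | step 6 | methyl (E)-5-[3,3-(ethylenedioxy)-1-methyl-6-oxo-2-vinylcyclohexyl]-3-oxopent-4-enoate (ring configuration as in 7) | O=C1CCC2(OCCO2)[C@H](C=C)[C@@]1(C)/C=C/C(=O)CC(=O)OC
F2 | step 6 | methyl 5-[3,3-(ethylenedioxy)-1-methyl-6-oxo-2-vinylcyclohexyl]-3-oxo-5-(pyrrolidin-1-yl)pentanoate (ring configuration as in 7, C1 amine epimers) | O=C1CCC2(OCCO2)[C@H](C=C)[C@@]1(C)C(N3CCCC3)CC(=O)CC(=O)OC
F3 | step 7 | methyl 8,8-(ethylenedioxy)-3-oxo-13,14,15,16,17,18-hexanorlabda-4,11-dien-19-oate | O3CCOC31CCC2=C(C(=O)OC)C(=O)CC[C@]2(C)[C@H]1C=C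
F4 | step 1 | 1,4-dioxaspiro[4.5]dec-6-en-8-one | O=C1C=CC2(OCCO2)CC1
F5 | step 1 | (S)-6-vinyl-1,4-dioxaspiro[4.5]decan-8-one | O=C1CCC2(OCCO2)[C@H](C=C)C1
F6 | step 1 | (S)-trimethyl[(10-vinyl-1,4-dioxaspiro[4.5]dec-7-en-8-yl)oxy]silane | C[Si](C)(C)OC1=CCC2(OCCO2)[C@H](C=C)C1
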